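**Retrosynthetic overview**
1. Late stage: the 13(16),14-diene comes from a terminal alkyne and ethene (enyne metathesis); 8-OH and 9-H come from syn hydroboration of a C8=C9 alkene; C9–C11 comes from Grignard addition to a C9 ketone whose oxygen is then removed.
2. Key disconnection: ring A is opened at C3–C4 and C1–C10, leading back to an aromatic ring B (silyl-protected 5-hydroxy-3-methylbenzofuran-2(3H)-one 5, from 2,6-dimethylbenzoquinone) and 1-chloro-3-iodopropane, joined in a [3+3] alkylation/dearomatization cascade.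
3. Enabling feature: the quaternary carbons C4 and C10 are 1,3-related across C5 and both border ring B. With ring B as a hydroquinone (O on C6 and C9) and C18 tied to O6 as a lactone, C4 is the enolizable C3 of a benzofuranone and C10 is the methyl-bearing ortho carbon of the C9 phenolate. C4–C5–C10 is thus a 1,3-dinucleophile, and the planar lactone forces the C19 and C20 methyl groups cis.
4. Ring order: ring B (aromatic, from the quinone), then the temporary five-membered lactone C18–O–C6, then ring A in the key step. The lactone is later opened by hydride; O6 is kept for the acetate and O9 is exchanged for the side chain.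

Key step: step 3

Remark: all locants in the text are labdane locants of the target (ring A: C1–C5, C10; ring B: C5–C10; C17 on C8; C18 and C19 on C4; C20 on C10). A center that is formed as a mixture and later removed (C9 in 11 and 12, C13 in 16) is written without configuration. In step 3 the catalyst antipode is the one that delivers Si-face alkylation.

Step 1
Reactants: 1 methyl propanoate
Product: 2 tert-butyl[(1-methoxyprop-1-en-1-yl)oxy]dimethylsilane (E/Z mixture)
Conditions: LiN(i-Pr)2, THF, −78 °C; t-BuMe2SiCl, DMPU, −78 to 23 °C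
Reagents that add atoms: tert-butyldimethylsilyl chloride, CC(C)(C)[Si](C)(C)Cl
Why: Kinetic ester enolization and O-silylation (ketene silyl acetal formation) should give 2; no stereocenter is formed and the alkene geometry is of no consequence.

Step 2
Reactants: 3 2,6-dimethyl-1,4-benzoquinone; 2 tert-butyl[(1-methoxyprop-1-en-1-yl)oxy]dimethylsilane
Product: 5 5-(tert-butyldimethylsilyloxy)-3,4,6-trimethyl-1-benzofuran-2(3H)-one, via hydroquinone silyl ether ester 4 (not isolated)
Conditions: t-BuMe2SiOTf (5 mol %), CH2Cl2, −78 to 0 °C; then camphor-10-sulfonic acid (10 mol %), toluene, 80 °C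
Reagents that add atoms: none
Why: Mukaiyama–Michael addition of the ketene silyl acetal to the only unsubstituted quinone carbon (future C5) with silyl transfer to the methyl-flanked oxygen (future O9), aromatization and acid-catalyzed lactonization of the free ortho phenol onto the ester should give 5; the C4 center is racemic and enolizable.

Step 3
Reactants: 5 5-(tert-butyldimethylsilyloxy)-3,4,6-trimethyl-1-benzofuran-2(3H)-one; 6 1-chloro-3-iodopropane
Product: 9 (2aS,5aR)-2a,5a,7-trimethyl-2a,3,4,5-tetrahydro-2H-naphtho[1,8-bc]furan-2,6(5aH)-dione, via C4-alkylated benzofuranone 7 (not isolated), via desilylated phenolate 8 (not isolated)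
Conditions: 4,4-dibutyl-2,6-bis(3,4,5-trifluorophenyl)-4,5-dihydro-3H-dinaphtho[2,1-c:1',2'-e]azepinium bromide (3 mol %), Cs2CO3 (solid), toluene, −20 °C; then Bu4NF, NaI (20 mol %), THF, 0 to 50 °C, 0.02 M
Reagents that add atoms: none
Why: Under solid–liquid phase-transfer conditions the chiral ammonium ion pair of the 2-oxidobenzofuran (enolate of 5) is C-alkylated by the iodide end of 6 in an SN2 step (bond C3–C4); fluoride then removes the aryl silyl ether, and the freed C9 phenolate attacks the tethered primary chloride through its methyl-bearing ortho carbon C10 (bond C1–C10), giving the cyclohexa-2,4-dienone 9. The closest known reaction types are the asymmetric phase-transfer alkylation of 3-substituted benzofuran-2(3H)-ones and the C-alkylation of 2,6-dialkylphenoxides to 6,6-disubstituted cyclohexa-2,4-dienones (intramolecular ortho-alkylative dearomatization). Ring A is closed in a 6-exo-tet (Ar2-6) mode; no other ring is closed, and the lactone ring survives as an enol lactone. C4 is set by the catalyst (Si-face alkylation gives 4S), and C10 is set by C4: the three-carbon tether lies on one face of the planar benzofuranone, so C1 must bond to C10 on that face and the C19 and C20 methyl groups end up cis, with C18 held in the lactone plane. The step needs C- over O-alkylation twice and a single alkylation by 6: the soft aromatic enolate and the iodide/chloride reactivity gap secure the first stage, the silyl ether keeps the phenol silent until then, and in the second stage O-alkylation would need an eight-membered ring while C10 is the only nucleophilic ring carbon in reach.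

Step 4
Reactants: 9 (2aS,5aR)-2a,5a,7-trimethyl-2a,3,4,5-tetrahydro-2H-naphtho[1,8-bc]furan-2,6(5aH)-dione; 10 2-(2-bromoethyl)-1,3-dioxolane (as its Grignard reagent)
Product: 12 (4aR,8S,8aR)-4-[2-(1,3-dioxolan-2-yl)ethyl]-4-hydroxy-8-(hydroxymethyl)-3,4a,8-trimethyl-4a,5,6,7,8,8a-hexahydronaphthalen-1(4H)-one (C9 epimers), via C9 tertiary alkoxide 11 (not isolated)
Conditions: 10, Mg, THF; add to 9, LaCl3·2LiCl (30 mol %), THF, −78 °C; then LiAlH4, −78 to 0 °C; NaOH (aq); K2CO3, MeOH, 23 °C
Reagents that add atoms: none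
Why: Lanthanum-promoted Grignard 1,2-addition to the C9 carbonyl of the dienone (the neopentyl enol-lactone carbonyl is slower) is followed by hydride opening of the enol lactone, which frees C18 as the primary alcohol and C6 as an enolate that is protonated at C5 and base-equilibrated to the trans ring fusion (thermodynamic control next to the C6 ketone, 5-H anti to C20); the C9 carbinol forms as a mixture that is erased in step 5.

Step 5
Reactants: 12 (4aR,8S,8aR)-4-[2-(1,3-dioxolan-2-yl)ethyl]-4-hydroxy-8-(hydroxymethyl)-3,4a,8-trimethyl-4a,5,6,7,8,8a-hexahydronaphthalen-1(4H)-one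
Product: 13 (4aR,8S,8aS)-4-[2-(1,3-dioxolan-2-yl)ethyl]-8-(hydroxymethyl)-3,4a,8-trimethyl-4a,5,6,7,8,8a-hexahydronaphthalen-1(2H)-one
Conditions: SmI2, HMPA, t-BuOH, THF, −78 °C
Reagents that add atoms: none
Why: Samarium diiodide reduction of a vinylogous α-hydroxy ketone should expel the C9 oxygen from the enone ketyl, and kinetic α-protonation (C7) of the samarium dienolate should give the β,γ-unsaturated ketone with the tetrasubstituted C8=C9 alkene; no stereocenter is created and both C9 epimers converge.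

Step 6
Reactants: 13 (4aR,8S,8aS)-4-[2-(1,3-dioxolan-2-yl)ethyl]-8-(hydroxymethyl)-3,4a,8-trimethyl-4a,5,6,7,8,8a-hexahydronaphthalen-1(2H)-one
Product: 14 (1R,4aR,8S,8aS)-4-[2-(1,3-dioxolan-2-yl)ethyl]-8-(hydroxymethyl)-3,4a,8-trimethyl-1,2,4a,5,6,7,8,8a-octahydronaphthalen-1-ol
Conditions: Li, NH3 (l), THF, MeOH, −78 °C
Reagents that add atoms: none
Why: Dissolving-metal ketone reduction should give the thermodynamically favored equatorial C6 alcohol (6R; hydroxyl cis to 5-H and trans to the axial C19 and C20 methyl groups), while the unactivated C8=C9 alkene and the acetal are inert.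

Step 7
Reactants: 14 (1R,4aR,8S,8aS)-4-[2-(1,3-dioxolan-2-yl)ethyl]-8-(hydroxymethyl)-3,4a,8-trimethyl-1,2,4a,5,6,7,8,8a-octahydronaphthalen-1-ol
Product: 15 (1R,3S,4S,4aR,8S,8aS)-4-[2-(1,3-dioxolan-2-yl)ethyl]-8-(hydroxymethyl)-3,4a,8-trimethyldecahydronaphthalene-1,3-diol
Conditions: BH3·THF, THF, 0 to 23 °C; NaOH (aq), H2O2, 0 to 40 °C
Reagents that add atoms: hydrogen peroxide, OO
Why: Brown hydroboration–oxidation should add B–H syn to the tetrasubstituted alkene from the face opposite the axial C20 methyl on the neighboring C10, with boron on the less hindered C8 and hydrogen on C9, and oxidation with retention then sets 8S (OH) and 9S (H) together.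

Step 8
Reactants: 15 (1R,3S,4S,4aR,8S,8aS)-4-[2-(1,3-dioxolan-2-yl)ethyl]-8-(hydroxymethyl)-3,4a,8-trimethyldecahydronaphthalene-1,3-diol
Product: 16 8,13-lactol of (4S,5S,6R,8S,9S,10R)-6,8,18-trihydroxy-14,15,16-trinorlabdan-13-al (anomer mixture)
Conditions: pyridinium p-toluenesulfonate (20 mol %), acetone/H2O, 50 °C
Reagents that add atoms: water, O
Why: Acid-catalyzed acetal hydrolysis should free the C13 aldehyde, which is held reversibly by the C8 hydroxyl as a six-membered lactol; no lasting stereocenter is formed.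

Step 9
Reactants: 16 8,13-lactol of (4S,5S,6R,8S,9S,10R)-6,8,18-trihydroxy-14,15,16-trinorlabdan-13-al
Product: 17 (1R,3S,4S,4aR,8S,8aS)-4-(but-3-yn-1-yl)-8-(hydroxymethyl)-3,4a,8-trimethyldecahydronaphthalene-1,3-diol
Conditions: dimethyl (1-diazo-2-oxopropyl)phosphonate, K2CO3, MeOH, 0 to 23 °C
Reagents that add atoms: dimethyl (1-diazo-2-oxopropyl)phosphonate, COP(=O)(OC)C(=[N+]=[N-])C(C)=O
Why: The Ohira–Bestmann variant of the Seyferth–Gilbert homologation on the open aldehyde form of the lactol should give the terminal alkyne (C13≡C14) under mild base that leaves all stereocenters untouched.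

Step 10
Reactants: 17 (1R,3S,4S,4aR,8S,8aS)-4-(but-3-yn-1-yl)-8-(hydroxymethyl)-3,4a,8-trimethyldecahydronaphthalene-1,3-diol
Product: 18 (1R,3S,4S,4aR,8S,8aS)-4-(but-3-yn-1-yl)-8-{[(tert-butyldimethylsilyl)oxy]methyl}-3,4a,8-trimethyldecahydronaphthalene-1,3-diol
Conditions: t-BuMe2SiCl, imidazole, CH2Cl2, 0 °C
Reagents that add atoms: tert-butyldimethylsilyl chloride, CC(C)(C)[Si](C)(C)Cl
Why: Silyl ether formation should be selective for the primary C18 hydroxyl over the hindered secondary C6 and tertiary C8 hydroxyls.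

Step 11
Reactants: 18 (1R,3S,4S,4aR,8S,8aS)-4-(but-3-yn-1-yl)-8-{[(tert-butyldimethylsilyl)oxy]methyl}-3,4a,8-trimethyldecahydronaphthalene-1,3-diol
Product: 19 (1R,3S,4S,4aR,8S,8aS)-4-(but-3-yn-1-yl)-8-{[(tert-butyldimethylsilyl)oxy]methyl}-3-hydroxy-3,4a,8-trimethyldecahydronaphthalen-1-yl acetate
Conditions: Ac2O, 4-(dimethylamino)pyridine (cat.), pyridine, CH2Cl2, 23 °C
Reagents that add atoms: acetic anhydride, CC(=O)OC(C)=O
Why: Nucleophile-catalyzed acetylation should take the only remaining secondary alcohol (C6), since the tertiary C8 alcohol does not react under these conditions.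

Step 12
Reactants: 19 (1R,3S,4S,4aR,8S,8aS)-4-(but-3-yn-1-yl)-8-{[(tert-butyldimethylsilyl)oxy]methyl}-3-hydroxy-3,4a,8-trimethyldecahydronaphthalen-1-yl acetate
Product: 20 (1R,3S,4S,4aR,8S,8aS)-4-(but-3-yn-1-yl)-3-hydroxy-8-(hydroxymethyl)-3,4a,8-trimethyldecahydronaphthalen-1-yl acetate
Conditions: HF·pyridine, THF, 0 to 23 °C
Reagents that add atoms: none
Why: Fluoride-mediated desilylation under buffered acidic conditions should free the C18 alcohol without acetyl migration or cleavage.

Step 13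
Reactants: 20 (1R,3S,4S,4aR,8S,8aS)-4-(but-3-yn-1-yl)-3-hydroxy-8-(hydroxymethyl)-3,4a,8-trimethyldecahydronaphthalen-1-yl acetate
Product: 21 (1R,3S,4S,4aR,8S,8aS)-3-hydroxy-8-(hydroxymethyl)-3,4a,8-trimethyl-4-(3-methylidenepent-4-en-1-yl)decahydronaphthalen-1-yl acetate
Conditions: ethene (1 atm), second-generation Grubbs catalyst RuCl2(=CHPh)(PCy3)(H2IMes) (5 mol %), toluene, 80 °C
Reagents that add atoms: ethene, C=C
Why: Ruthenium-carbene-catalyzed cross enyne metathesis of the terminal alkyne with ethene should give the 2-substituted buta-1,3-diene (C13=C16 and C14=C15) without touching the alcohols or the acetate; no stereocenter is formed.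

**Compound list**
1 | methyl propanoate | CCC(=O)OC | starting material
2 | tert-butyl[(1-methoxyprop-1-en-1-yl)oxy]dimethylsilane (E/Z mixture) | CC=C(OC)O[Si](C)(C)C(C)(C)C | intermediate
3 | 2,6-dimethyl-1,4-benzoquinone | CC1=CC(=O)C=C(C)C1=O | starting material
4 | methyl 2-[5-(tert-butyldimethylsilyloxy)-2-hydroxy-4,6-dimethylphenyl]propanoate (racemic) | COC(=O)C(C)c1c(O)cc(C)c(O[Si](C)(C)C(C)(C)C)c1C | intermediate
5 | 5-(tert-butyldimethylsilyloxy)-3,4,6-trimethyl-1-benzofuran-2(3H)-one (racemic, C3 labile) | CC1C(=O)Oc2cc(C)c(O[Si](C)(C)C(C)(C)C)c(C)c12 | intermediate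
6 | 1-chloro-3-iodopropane | ClCCCI | starting material
7 | (3S)-5-(tert-butyldimethylsilyloxy)-3-(3-chloropropyl)-3,4,6-trimethyl-1-benzofuran-2(3H)-one | C[C@@]1(CCCCl)C(=O)Oc2cc(C)c(O[Si](C)(C)C(C)(C)C)c(C)c12 | intermediate
8 | (3S)-3-(3-chloropropyl)-5-hydroxy-3,4,6-trimethyl-1-benzofuran-2(3H)-one (present as its tetrabutylammonium phenolate) | C[C@@]1(CCCCl)C(=O)Oc2cc(C)c(O)c(C)c12 | intermediate
9 | (2aS,5aR)-2a,5a,7-trimethyl-2a,3,4,5-tetrahydro-2H-naphtho[1,8-bc]furan-2,6(5aH)-dione (labdane locants 4S,10R; C19 and C20 cis) | CC1=CC2=C3[C@](C)(CCC[C@@]3(C)C1=O)C(=O)O2 | intermediate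
10 | 2-(2-bromoethyl)-1,3-dioxolane | BrCCC1OCCO1 | starting material
11 | (2aS,5aR)-6-[2-(1,3-dioxolan-2-yl)ethyl]-6-hydroxy-2a,5a,7-trimethyl-2a,3,4,5,5a,6-hexahydro-2H-naphtho[1,8-bc]furan-2-one (C9 epimers; magnesium alkoxide in the flask) | CC1=CC2=C3[C@](C)(CCC[C@@]3(C)C1(O)CCC4OCCO4)C(=O)O2 | intermediate
12 | (4aR,8S,8aR)-4-[2-(1,3-dioxolan-2-yl)ethyl]-4-hydroxy-8-(hydroxymethyl)-3,4a,8-trimethyl-4a,5,6,7,8,8a-hexahydronaphthalen-1(4H)-one (trans-fused; C9 epimers) | OC[C@@]1(C)CCC[C@]2(C)[C@@H]1C(=O)C=C(C)C2(O)CCC3OCCO3 | intermediate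
13 | (4aR,8S,8aS)-4-[2-(1,3-dioxolan-2-yl)ethyl]-8-(hydroxymethyl)-3,4a,8-trimethyl-4a,5,6,7,8,8a-hexahydronaphthalen-1(2H)-one | OC[C@@]1(C)CCC[C@]2(C)[C@@H]1C(=O)CC(C)=C2CCC3OCCO3 | intermediate
14 | (1R,4aR,8S,8aS)-4-[2-(1,3-dioxolan-2-yl)ethyl]-8-(hydroxymethyl)-3,4a,8-trimethyl-1,2,4a,5,6,7,8,8a-octahydronaphthalen-1-ol | OC[C@@]1(C)CCC[C@]2(C)[C@@H]1[C@H](O)CC(C)=C2CCC3OCCO3 | intermediate
15 | (1R,3S,4S,4aR,8S,8aS)-4-[2-(1,3-dioxolan-2-yl)ethyl]-8-(hydroxymethyl)-3,4a,8-trimethyldecahydronaphthalene-1,3-diol (labdane locants 4S,5S,6R,8S,9S,10R) | OC[C@@]1(C)CCC[C@]2(C)[C@@H]1[C@H](O)C[C@](C)(O)[C@H]2CCC3OCCO3 | intermediate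
16 | 8,13-lactol of (4S,5S,6R,8S,9S,10R)-6,8,18-trihydroxy-14,15,16-trinorlabdan-13-al (anomer mixture; in equilibrium with the open hydroxy aldehyde) | OC[C@@]1(C)CCC[C@]2(C)[C@@H]1[C@H](O)C[C@]3(C)OC(O)CC[C@@H]23 | intermediate
17 | (1R,3S,4S,4aR,8S,8aS)-4-(but-3-yn-1-yl)-8-(hydroxymethyl)-3,4a,8-trimethyldecahydronaphthalene-1,3-diol | OC[C@@]1(C)CCC[C@]2(C)[C@@H]1[C@H](O)C[C@](C)(O)[C@H]2CCC#C | intermediate
18 | (1R,3S,4S,4aR,8S,8aS)-4-(but-3-yn-1-yl)-8-{[(tert-butyldimethylsilyl)oxy]methyl}-3,4a,8-trimethyldecahydronaphthalene-1,3-diol | CC(C)(C)[Si](C)(C)OC[C@@]1(C)CCC[C@]2(C)[C@@H]1[C@H](O)C[C@](C)(O)[C@H]2CCC#C | intermediate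
19 | (1R,3S,4S,4aR,8S,8aS)-4-(but-3-yn-1-yl)-8-{[(tert-butyldimethylsilyl)oxy]methyl}-3-hydroxy-3,4a,8-trimethyldecahydronaphthalen-1-yl acetate | CC(C)(C)[Si](C)(C)OC[C@@]1(C)CCC[C@]2(C)[C@@H]1[C@H](OC(C)=O)C[C@](C)(O)[C@H]2CCC#C | intermediate
20 | (1R,3S,4S,4aR,8S,8aS)-4-(but-3-yn-1-yl)-3-hydroxy-8-(hydroxymethyl)-3,4a,8-trimethyldecahydronaphthalen-1-yl acetate | OC[C@@]1(C)CCC[C@]2(C)[C@@H]1[C@H](OC(C)=O)C[C@](C)(O)[C@H]2CCC#C | intermediate
21 | (1R,3S,4S,4aR,8S,8aS)-3-hydroxy-8-(hydroxymethyl)-3,4a,8-trimethyl-4-(3-methylidenepent-4-en-1-yl)decahydronaphthalen-1-yl acetate (labdane locants 4S,5S,6R,8S,9S,10R) | C=CC(=C)CC[C@H]1[C@]2(C)CCC[C@](C)(CO)[C@H]2[C@H](OC(C)=O)C[C@]1(C)O | target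

Total step count: 13
Longest linear sequence: 13 steps (1 to 21)

**Steps most likely to fail**

Step 3. The ion-pair alkylation of the small 3-methyl enolate may show poor facial discrimination, and during ring closure the phenolate may be O-alkylated intermolecularly or oligomerize. The fallback sets out from 5 and makes the two bonds in separate, individually precedented steps. Organocatalytic Michael addition of 5 to acrolein (1-[3,5-bis(trifluoromethyl)phenyl]-3-[(8α,9S)-6'-methoxycinchonan-9-yl]thiourea, CH2Cl2, −40 °C) should give (3S)-5-(tert-butyldimethylsilyloxy)-3,4,6-trimethyl-3-(3-oxopropyl)-1-benzofuran-2(3H)-one F1. NaBH4 in MeOH at −40 °C should give (3S)-5-(tert-butyldimethylsilyloxy)-3-(3-hydroxypropyl)-3,4,6-trimethyl-1-benzofuran-2(3H)-one F2, and an Appel reaction (I2, PPh3, imidazole) should give (3S)-5-(tert-butyldimethylsilyloxy)-3-(3-iodopropyl)-3,4,6-trimethyl-1-benzofuran-2(3H)-one F3. Bu4NF in dilute THF then triggers desilylation and the same ortho-alkylative dearomatization, and the route is rejoined at 9.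

Step 7. Boron may be delivered to C9 instead of C8, or the hindered tetrasubstituted alkene may not react. The fallback sets out from 14 and uses a radical epoxide opening instead of the concerted addition. m-Chloroperbenzoic acid should epoxidize C8=C9 on the face opposite the C20 methyl (assisted by the C6 hydroxyl) to give the 8,9-epoxide of 14 with the oxygen trans to C20, F4. Cp2TiCl (trivalent titanium, made from Cp2TiCl2 and Zn) with 1,4-cyclohexadiene should then cleave the more congested C9–O bond homolytically; the tertiary C9 radical takes a hydrogen atom on the open face, and the route is rejoined at 15.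

Step 5. Loss of the free tertiary hydroxyl may be slow, the dienolate may be protonated at C9 instead of C7, or the ketone may be over-reduced. The fallback sets out from 9 and installs the C9 substituent by cross-coupling. LiBH(s-Bu)3 should add hydride to C7, and trapping the C9 enolate with PhNTf2 should give (2aS,5aR)-2a,5a,7-trimethyl-2-oxo-2a,3,4,5,5a,8-hexahydro-2H-naphtho[1,8-bc]furan-6-yl trifluoromethanesulfonate F5. Negishi coupling with the zinc reagent made from 10 (Zn, LiCl) under Pd(dppf)Cl2 catalysis should give (2aS,5aS)-6-[2-(1,3-dioxolan-2-yl)ethyl]-2a,5a,7-trimethyl-2a,3,4,5,5a,8-hexahydro-2H-naphtho[1,8-bc]furan-2-one F6 (same spatial arrangement as 9). LiAlH4 then opens the enol lactone as in step 4, and after base equilibration at C5 the route is rejoined at 13.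

**Further compounds**
F1 | step 3 | (3S)-5-(tert-butyldimethylsilyloxy)-3,4,6-trimethyl-3-(3-oxopropyl)-1-benzofuran-2(3H)-one | C[C@@]1(CCC=O)C(=O)Oc2cc(C)c(O[Si](C)(C)C(C)(C)C)c(C)c12
F2 | step 3 | (3S)-5-(tert-butyldimethylsilyloxy)-3-(3-hydroxypropyl)-3,4,6-trimethyl-1-benzofuran-2(3H)-one | C[C@@]1(CCCO)C(=O)Oc2cc(C)c(O[Si](C)(C)C(C)(C)C)c(C)c12
F3 | step 3 | (3S)-5-(tert-butyldimethylsilyloxy)-3-(3-iodopropyl)-3,4,6-trimethyl-1-benzofuran-2(3H)-one | C[C@@]1(CCCI)C(=O)Oc2cc(C)c(O[Si](C)(C)C(C)(C)C)c(C)c12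
F4 | step 7 | 8,9-epoxide of 14 with the epoxide oxygen trans to the C20 methyl | OC[C@@]1(C)CCC[C@]2(C)[C@@H]1[C@H](O)C[C@]3(C)O[C@]23CCC4OCCO4
F5 | step 5 | (2aS,5aR)-2a,5a,7-trimethyl-2-oxo-2a,3,4,5,5a,8-hexahydro-2H-naphtho[1,8-bc]furan-6-yl trifluoromethanesulfonate | CC1=C(OS(=O)(=O)C(F)(F)F)[C@]2(C)CCC[C@]3(C)C(=O)OC(C1)=C23
F6 | step 5 | (2aS,5aS)-6-[2-(1,3-dioxolan-2-yl)ethyl]-2a,5a,7-trimethyl-2a,3,4,5,5a,8-hexahydro-2H-naphtho[1,8-bc]furan-2-one | CC1=C(CCC4OCCO4)[C@]2(C)CCC[C@]3(C)C(=O)OC(C1)=C23
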